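Atoms are named by the numbering of the target throughout: pyran O2, C1, C3, C4; ring-fusion carbons C4a and C8a; carbocycle C5–C8; side chain Cq (tertiary carbinol), Cb=Ca (alkene), oxolane O1′ and C2′–C5′.

## The problem

The target is a 7,8-dihydro-6H-isochromen-6-one: a 4-alkylidene-4H-pyran (O2, C1, C8a, C4a, C4, C3) fused along C4a–C8a to a carbocycle (C4a, C5, C6, C7, C8, C8a) that is not aromatic. The usual route through a benzene ring and late dearomatisation therefore does not deliver the C8 carbinol. Two of the five stereocentres form a trans diol in the carbocycle, tertiary C7 (S) beside secondary C8 (R); C7 can control C8 and nothing else. The other three lie in the C3 side chain: the tertiary carbinol Cq (S) and the trans-related C2′ and C3′ (both S) of the oxolane, which are adjacent and can be set together. Cq is separated from the oxolane by the E-trisubstituted alkene Cb=Ca and from the ring system by sp2 carbons, so the two halves must be made enantiopure separately and joined without creating a stereocentre. Several groups are fragile: C8(OH)–C7–C6(=O) is a β-hydroxy ketone open to retro-aldol cleavage, the Cq hydroxyl is tertiary and doubly allylic, C8 is allylic to the enol ether C8a=C1, and the pyran is a vinylogous ester. The enabling feature is that C7 carries a methyl group, a hydroxyl group and two oxidised carbons (C6 ketone, C8 carbinol), which is the substitution pattern of C2 of lactic acid. C5, C4a, C8a and C4 are the four carbons of a 3-methylbut-2-enoyl unit on C6; because C7 is quaternary this enone can enolise only at its γ-methyl groups, and one of them, C8a, can reach C8 to close the carbocycle.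

## Retrosynthesis

**Protecting groups and pyran (28 ⇒ 27 ⇒ 26).** The three hydroxyls of 28 are carried as triethylsilyl ethers in 27 and released last. Cutting the enol-ether bond O2–C1 of 27 gives 26, in which C3 is a ketone and C1 is a methoxymethylidene carbon on C8a, that is, a masked 1,5-dicarbonyl compound. This cut is preferred to an alkyne cycloisomerisation onto an aromatic aldehyde, which would give the 6,8-dione level and leave C8 to an uncontrolled late reduction. The forward reaction only has to expel methanol under mild acid, and no stereocentre is involved.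

**C3–C4 (26 ⇒ 14 + 25).** This bond divides the molecule into a carbocyclic half 14 (two stereocentres) and a side-chain ester 25 (three stereocentres and the alkene). It is preferred to Cq–C3, which would require an uncontrolled addition to a ketone beside the pyran. The forward Claisen-type acylation needs the C4 methyl anion of 14 to react at its terminal carbon; the ester cannot enolise because Cq is quaternary.

**C8a–C1 (14 ⇒ 13 ⇒ 12 ⇒ 11 ⇒ 10).** The one-carbon unit is removed from C8a, leaving cyclohexenone 10. It must be installed before the acylation, because afterwards C4 would be the most nucleophilic carbon. The forward sequence is silylation to 11 and 12 (endocyclic silyl dienol ether), γ-attack of an orthoformate to give acetal 13, and loss of methanol to 14, after which the C4 methyl is the only enolisable position.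

**C8–C8a, the key step (10 ⇒ 9).** Cutting this bond opens the carbocycle to keto aldehyde 9, which has one stereocentre and no ring. The forward vinylogous aldol closure has to set C8 trans to the C7 oxygen. No other ring bond can be cut as cleanly, because C7 already holds both carbonyl carbons.

**C6–C7 and the lactic acid centre (9 ⇒ 8 ⇒ 7 ⇒ 6 ⇒ 5 ⇒ 3 + 4; 3 ⇒ 1 + 2).** Aldehyde 9 comes from silyl ether 8, keto diol 7 and triol 6 by oxidation-state and protecting-group changes. Triol 6 is the reduction product of aldol adduct 5, made from the dioxolanone 3 of (S)-lactic acid 1 and pivalaldehyde 2 by addition of its enolate to 3-methylbut-2-enal 4. The lactic acid carboxyl becomes C8 and the enal carbonyl carbon becomes C6. The enolate has to add with retention of the lactic acid configuration.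

**Side chain (25 ⇒ 24 ⇒ 23 ⇒ 22 ⇒ 21 ⇒ 20 ⇒ 19 ⇒ 18 ⇒ 16 + 17; 16 ⇒ 15 + 2).** Cq is again a lactic acid C2, this time with the carboxyl as C3, which calls for (R)-lactic acid 15 and its dioxolanone 16. Ester 25 and hydroxy ester 24 come from dioxolanone 23 by methanolysis. The oxolane of 23 is opened at O1′–C5′ to tosylate 22 and diol 21, and 21 comes from homoallylic alcohol 20 by hydroboration. Cutting C2′–C3′ of 20 by an anti-crotylation leads to enal 19, whose E alkene and Cq–Cb bond arise from 16 and 3-ethoxy-2-methylprop-2-enal 17 through adduct 18. The crotylation has to be reagent-controlled because Cq is too remote to help.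

## Roads not taken

All three alternatives address only the side chain; none builds the carbocycle or its trans diol.

**Alternative 1:** The Cb–Cq bond is cut. Carbamate A1 is lithiated with s-BuLi and TMEDA and trapped by the E-alkenyl pinacol boronate A2. The alkenyl group then shifts from boron to carbon with loss of the carbamate, and H2O2/NaOH converts C–B into the C–OH of alkynol A3.
- Merits: Cq and the alkene geometry arrive in one stereospecific operation from a cheap secondary alcohol, and the silylalkyne of A3 is a handle for the classical coupling and cycloisomerisation route to isochromenones.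
- Weak points: a lithiated propargylic carbamate is less configurationally secure than the benzylic cases and can react through its allenyl form. A2 still needs the complete oxolane. The alkyne endgame presupposes an aromatic ortho-halo aldehyde, which the 7,8-dihydro ring with its diol is not.
- Comparison: for Cq alone this road is at least as direct as the chosen one, and it avoids the hindered acylation of step 17. The chosen plan sets against it a Cq centre fixed by enolate addition trans to a tert-butyl group and an acyl group at C3 that matches the 1,5-dicarbonyl closure of a non-aromatic pyran.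

**Alternative 2:** The O1′–C5′ bond is cut and the oxolane carbons are taken from L-isoleucine A4, whose two centres become C2′ and C3′. Hydroxy pivalate A5 is converted by PhI(OAc)2 and I2 under visible light into its alkoxy radical, which abstracts a hydrogen from the δ-methyl group; the iodide formed is displaced by the hydroxyl to give oxolane A6.
- Merits: both oxolane centres come from the chiral pool with no chiral reagent.
- Weak points: hydrogen abstraction from a primary C–H bond competes with β-scission of the alkoxy radical. A6 is only a five-carbon piece; C2′ would pass through an epimerisable α-alkoxy aldehyde, and the alkene and Cq remain to be built.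
- Comparison: in economy of chirality this road is better than step 12, which consumes two isopinocampheyl groups. The chosen plan sets against it closed-shell reactions throughout and an oxolane formed on a chain that already carries Cq and the alkene.

**Alternative 3:** The O1′–C2′ bond is cut in the SN2′ sense. Pd(PPh3)4 (zerovalent palladium) ionises the Cq–Cb oxirane of epoxy alcohol A7 to a π-allyl complex, and the C5′ hydroxyl attacks C2′. This closes the oxolane and reveals the E alkene and the free Cq hydroxyl of A8.
- Merits: one catalytic step forms the ring and the alkene and frees the carbinol, with Cq from a reagent-controlled epoxidation.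
- Weak points: C2′ and the alkene geometry both depend on one π-allyl intermediate that starts anti-substituted and can isomerise before it is trapped. The Z-trisubstituted alkene of A7 is itself demanding. A8 carries C3 as a silyloxymethyl group that must be deprotected and oxidised before coupling.
- Comparison: in bond economy this road is better than steps 12–14. The chosen plan sets against it that C2′/C3′, the alkene and Cq are each fixed by a separate, well-understood element, and that C3 arrives at the acyl oxidation level.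

Key step: step 7

Remark on the chemistry: centres that are later oxidised or eliminated (the carbinol carbon of 5, 6 and 18; C4 of 13) are carried as epimer mixtures, and 14 is drawn as its E enol ether although either geometry serves.

## Route

Step 1
Reactants: 1 (S)-lactic acid; 2 pivalaldehyde
Product: 3 (2S,5S)-2-tert-butyl-5-methyl-1,3-dioxolan-4-one
Conditions: p-TsOH·H2O (cat.), H2SO4 (cat.), pentane, reflux, Dean–Stark; crystallisation from pentane/Et2O at −78 °C
Reagents that add atoms: none
Why: Acid-catalysed acetalisation with removal of water gives the dioxolanone; the lactic acid centre directs the acetal carbon to the cis isomer, which is purified by crystallisation (first stage of self-regeneration of a stereocentre).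

Step 2
Reactants: 3 (2S,5S)-2-tert-butyl-5-methyl-1,3-dioxolan-4-one; 4 3-methylbut-2-enal
Product: 5 (2S,5R)-2-tert-butyl-5-[(1RS)-1-hydroxy-3-methylbut-2-en-1-yl]-5-methyl-1,3-dioxolan-4-one
Conditions: LiN(i-Pr)2, THF, −78 °C; then 4, −78 °C; AcOH quench at −78 °C
Reagents that add atoms: none
Why: Aldol addition (1,2-mode) of the lithium enolate; the tert-butyl group shields one face, so the enal enters trans to it and the quaternary centre keeps the lactic acid sense of hydroxyl and methyl. The carbinol epimers converge in step 4.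

Step 3
Reactants: 5 (2S,5R)-2-tert-butyl-5-[(1RS)-1-hydroxy-3-methylbut-2-en-1-yl]-5-methyl-1,3-dioxolan-4-one
Product: 6 (2S,3RS)-2,5-dimethylhex-4-ene-1,2,3-triol
Conditions: LiAlH4, THF, 0 °C; Fieser work-up
Reagents that add atoms: none
Why: Hydride reduction of the acylal lactone; the hemiacetal fragment collapses to pivalaldehyde, which is reduced to neopentyl alcohol, and the quaternary centre is untouched.

Step 4
Reactants: 6 (2S,3RS)-2,5-dimethylhex-4-ene-1,2,3-triol
Product: 7 (2S)-1,2-dihydroxy-2,5-dimethylhex-4-en-3-one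
Conditions: MnO2 (activated, excess), acetone, rt
Reagents that add atoms: none
Why: MnO2 oxidises the allylic secondary alcohol selectively and leaves the saturated primary and tertiary hydroxyls; both carbinol epimers give the same enone.

Step 5
Reactants: 7 (2S)-1,2-dihydroxy-2,5-dimethylhex-4-en-3-one
Product: 8 (2S)-2,5-dimethyl-1,2-bis(triethylsilyloxy)hex-4-en-3-one
Conditions: TESOTf (2.5 equiv), 2,6-lutidine, CH2Cl2, −78 → 0 °C
Reagents that add atoms: triethylsilyl trifluoromethanesulfonate, CC[Si](CC)(CC)OS(=O)(=O)C(F)(F)F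
Why: The silyl triflate with a hindered pyridine base silylates the primary and the tertiary α-ketol hydroxyl alike; the non-basic conditions avoid retro-aldol loss of formaldehyde.

Step 6
Reactants: 8 (2S)-2,5-dimethyl-1,2-bis(triethylsilyloxy)hex-4-en-3-one
Product: 9 (2S)-2,5-dimethyl-3-oxo-2-(triethylsilyloxy)hex-4-enal
Conditions: (COCl)2, DMSO, CH2Cl2, −78 → −40 °C; Et3N, −78 → 0 °C
Reagents that add atoms: none
Why: Direct Swern oxidation of a primary triethylsilyl ether: chlorodimethylsulfonium chloride cleaves the unhindered primary silyl ether and oxidises its carbon in the same flask, while the tertiary silyl ether stays. The aldehyde has no α-hydrogen, so the centre cannot epimerise.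

Step 7
Reactants: 9 (2S)-2,5-dimethyl-3-oxo-2-(triethylsilyloxy)hex-4-enal
Product: 10 (5R,6S)-5-hydroxy-3,6-dimethyl-6-(triethylsilyloxy)cyclohex-2-en-1-one
Conditions: KOt-Bu (0.2 equiv), THF/t-BuOH (4:1), −30 → 0 °C; AcOH quench
Reagents that add atoms: none
Why: Catalytic KOt-Bu removes a γ-proton of the 3-methylbut-2-enoyl ketone (C7 is quaternary, so there is no α′-proton), and proton exchange with t-BuOH through the β,γ-unsaturated isomer equilibrates the dienolate geometries until the one with C7 and C4a cis on C5=C6 is populated. Its terminal carbon C8a adds to the aldehyde carbon C8, and t-BuOH protonates the potassium aldolate and regenerates the base. The closest known reaction type is the base-mediated intramolecular vinylogous aldol cyclisation of γ-enolisable enones onto tethered aldehydes. The carbocycle closes in the 6-(enolendo)-exo-trig mode, which is allowed; attack through the α-carbon C5 would give a four-membered ring and is reversible. The new centre C8 is controlled by C7: with the non-chelating potassium ion and a silyl ether the aldehyde should react in the conformer whose C=O dipole opposes the C7–O bond (Cornforth arrangement), and the tether through C6 then leads to the trans-diaxial aldolate, which is 5R in 10. The step needs closure to outrun deformylation of the non-enolisable β-keto aldehyde, which the hindered, weakly nucleophilic alkoxide in catalytic amount at low temperature should secure. It also needs the aldol to survive vinylogous dehydration, for which the reaction is kept short and quenched with acetic acid.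

Step 8
Reactants: 10 (5R,6S)-5-hydroxy-3,6-dimethyl-6-(triethylsilyloxy)cyclohex-2-en-1-one
Product: 12 (5R,6S)-3,6-dimethyl-1,5,6-tris(triethylsilyloxy)cyclohexa-1,3-diene, via bis-silyl enone 11 (not isolated)
Conditions: TESOTf (3.5 equiv), Et3N (6 equiv), CH2Cl2, 0 °C → rt; non-aqueous work-up
Reagents that add atoms: triethylsilyl trifluoromethanesulfonate, CC[Si](CC)(CC)OS(=O)(=O)C(F)(F)F
Why: The silyl triflate first silylates the C8 hydroxyl (11) and then O-silylates the enone (soft enolisation); only γ-hydrogens are available, and with the amine triflate present the dienol ethers should equilibrate to the more substituted endocyclic diene C4a=C8a.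

Step 9
Reactants: 12 (5R,6S)-3,6-dimethyl-1,5,6-tris(triethylsilyloxy)cyclohexa-1,3-diene
Product: 14 (4E,5R,6S)-4-(methoxymethylidene)-3,6-dimethyl-5,6-bis(triethylsilyloxy)cyclohex-2-en-1-one, via dimethyl acetal 13 (not isolated)
Conditions: HC(OMe)3, TMSOTf (0.1 equiv), CH2Cl2, −78 °C; then i-Pr2NEt (3 equiv), TMSOTf (1.5 equiv), −78 → 0 °C; aq. NaHCO3
Reagents that add atoms: trimethyl orthoformate, COC(OC)OC
Why: Vinylogous Mukaiyama reaction: the dimethoxycarbenium ion attacks the γ-terminus C8a of the silyl dienol ether and restores the enone (13). The silyl triflate with the amine base then removes one methoxy group together with the C8a hydrogen (acetal-to-enol-ether elimination), giving the cross-conjugated vinylogous ester and erasing the C8a centre. After this step the C4 methyl is the only enolisable position.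

Step 10
Reactants: 15 (R)-lactic acid; 2 pivalaldehyde
Product: 16 (2R,5R)-2-tert-butyl-5-methyl-1,3-dioxolan-4-one
Conditions: p-TsOH·H2O (cat.), H2SO4 (cat.), pentane, reflux, Dean–Stark; crystallisation at −78 °C
Reagents that add atoms: none
Why: As step 1 in the enantiomeric series; (R)-lactic acid is needed because here the carboxyl carbon becomes C3 and the incoming carbon becomes Cb.

Step 11
Reactants: 16 (2R,5R)-2-tert-butyl-5-methyl-1,3-dioxolan-4-one; 17 (2E)-3-ethoxy-2-methylprop-2-enal
Product: 19 (2R,5S)-2-tert-butyl-5-methyl-5-[(1E)-2-methyl-3-oxoprop-1-en-1-yl]-1,3-dioxolan-4-one, via aldol adduct 18 (not isolated)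
Conditions: LiN(i-Pr)2, THF, −78 °C; 17, −78 °C; then 1 M aq. HCl, THF, 0 °C → rt
Reagents that add atoms: water, O
Why: Aldol addition of the enolate trans to the tert-butyl group sets Cq; acid then transposes the β-hydroxy enol ether with loss of ethanol, the β-alkoxy enal acting as a masked malondialdehyde (Stork–Danheiser-type transposition). Conjugate addition–elimination would give the same enal, and the E isomer with the quaternary carbon trans to the formyl group is the stable one.

Step 12
Reactants: 19 (2R,5S)-2-tert-butyl-5-methyl-5-[(1E)-2-methyl-3-oxoprop-1-en-1-yl]-1,3-dioxolan-4-one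
Product: 20 (2R,5S)-2-tert-butyl-5-[(1E,3S,4S)-3-hydroxy-2,4-dimethylhexa-1,5-dien-1-yl]-5-methyl-1,3-dioxolan-4-one
Conditions: (E)-but-2-ene, n-BuLi, KOt-Bu, THF, −78 → −50 °C; (−)-Ipc2BOMe, −78 °C; BF3·OEt2; then 19, −78 °C; 30% H2O2, aq. NaOAc, 0 °C → rt
Reagents that add atoms: (E)-crotyldiisopinocampheylborane made in the flask from (E)-but-2-ene and (−)-Ipc2BOMe, C/C=C/CB([C@@H]1C[C@@H]2C[C@H]([C@H]1C)C2(C)C)[C@@H]1C[C@@H]2C[C@H]([C@H]1C)C2(C)C
Why: Brown crotylboration: the E-crotylborane reacts through a chair transition state to give the anti homoallylic alcohol, and the isopinocampheyl groups of the (+)-α-pinene series direct attack to the aldehyde face that gives the 3S carbinol (reagent control; the remote quaternary centre has no say). The buffered peroxide work-up spares the dioxolanone.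

Step 13
Reactants: 20 (2R,5S)-2-tert-butyl-5-[(1E,3S,4S)-3-hydroxy-2,4-dimethylhexa-1,5-dien-1-yl]-5-methyl-1,3-dioxolan-4-one
Product: 21 (2R,5S)-2-tert-butyl-5-[(1E,3S,4S)-3,6-dihydroxy-2,4-dimethylhex-1-en-1-yl]-5-methyl-1,3-dioxolan-4-one
Conditions: 9-BBN (3 equiv), THF, 0 °C → rt; 30% H2O2, aq. NaOAc, 0 °C → rt
Reagents that add atoms: hydrogen peroxide, OO
Why: Anti-Markovnikov hydroboration–oxidation; 9-BBN attacks only the monosubstituted alkene and leaves the trisubstituted alkene and the lactone.

Step 14
Reactants: 21 (2R,5S)-2-tert-butyl-5-[(1E,3S,4S)-3,6-dihydroxy-2,4-dimethylhex-1-en-1-yl]-5-methyl-1,3-dioxolan-4-one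
Product: 23 (2R,5S)-2-tert-butyl-5-methyl-5-{(1E)-2-[(2S,3S)-3-methyloxolan-2-yl]prop-1-en-1-yl}-1,3-dioxolan-4-one, via primary tosylate 22 (not isolated)
Conditions: TsCl (1.2 equiv), pyridine, DMAP (cat.), 0 → 50 °C
Reagents that add atoms: none
Why: Selective sulfonylation of the primary hydroxyl and 5-exo-tet displacement by the secondary hydroxyl (Williamson-type cycloetherification); no bond at C2′ or C3′ is broken, so the anti diol becomes the trans-2,3-disubstituted oxolane.

Step 15
Reactants: 23 (2R,5S)-2-tert-butyl-5-methyl-5-{(1E)-2-[(2S,3S)-3-methyloxolan-2-yl]prop-1-en-1-yl}-1,3-dioxolan-4-one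
Product: 24 methyl (2S,3E)-2-hydroxy-2-methyl-4-[(2S,3S)-3-methyloxolan-2-yl]pent-3-enoate
Conditions: K2CO3 (0.2 equiv), MeOH, 0 °C → rt
Reagents that add atoms: methanol, CO
Why: Transesterification of the acylal lactone; the hemiacetal alkoxide loses pivalaldehyde and frees the tertiary hydroxyl. Cq has no α-hydrogen and cannot epimerise.

Step 16
Reactants: 24 methyl (2S,3E)-2-hydroxy-2-methyl-4-[(2S,3S)-3-methyloxolan-2-yl]pent-3-enoate
Product: 25 methyl (2S,3E)-2-methyl-4-[(2S,3S)-3-methyloxolan-2-yl]-2-(triethylsilyloxy)pent-3-enoate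
Conditions: TESOTf, 2,6-lutidine, CH2Cl2, −78 → 0 °C
Reagents that add atoms: triethylsilyl trifluoromethanesulfonate, CC[Si](CC)(CC)OS(=O)(=O)C(F)(F)F
Why: Silylation of the tertiary α-hydroxy ester; the ether prevents formation of an alkoxide that would deactivate the ester in step 17.

Step 17
Reactants: 14 (4E,5R,6S)-4-(methoxymethylidene)-3,6-dimethyl-5,6-bis(triethylsilyloxy)cyclohex-2-en-1-one; 25 methyl (2S,3E)-2-methyl-4-[(2S,3S)-3-methyloxolan-2-yl]-2-(triethylsilyloxy)pent-3-enoate
Product: 26 (4E,5R,6S)-4-(methoxymethylidene)-6-methyl-3-{(3S,4E)-3-methyl-5-[(2S,3S)-3-methyloxolan-2-yl]-2-oxo-3-(triethylsilyloxy)hex-4-en-1-yl}-5,6-bis(triethylsilyloxy)cyclohex-2-en-1-one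
Conditions: 14, LiN(i-Pr)2 (2.2 equiv), THF, −78 °C; 25, −78 → −20 °C; AcOH quench
Reagents that add atoms: none
Why: Claisen-type acylation: the base removes a hydrogen of the C4 methyl group, the only enolisable position of 14, and the dienolate attacks the non-enolisable ester through its terminal carbon, because attack at C5 would break the vinylogous ester conjugation (the behaviour known for 3-alkoxybut-2-enoate and 2-methyl-4-pyranone anions). The second equivalent of base deprotonates the product and shields the new ketone.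

Step 18
Reactants: 26 (4E,5R,6S)-4-(methoxymethylidene)-6-methyl-3-{(3S,4E)-3-methyl-5-[(2S,3S)-3-methyloxolan-2-yl]-2-oxo-3-(triethylsilyloxy)hex-4-en-1-yl}-5,6-bis(triethylsilyloxy)cyclohex-2-en-1-one
Product: 27 (7S,8R)-7-methyl-3-{(2S,3E)-4-[(2S,3S)-3-methyloxolan-2-yl]-2-(triethylsilyloxy)pent-3-en-2-yl}-7,8-bis(triethylsilyloxy)-7,8-dihydro-6H-isochromen-6-one
Conditions: PPTS (0.2 equiv), CH2Cl2, rt
Reagents that add atoms: none
Why: Acid-catalysed cyclodehydration of the masked 1,5-dicarbonyl compound: the enol oxygen of the C3 ketone adds to C1 and methanol is expelled (addition–elimination at a vinylogous ester), giving the fully conjugated pyran. No stereocentre takes part.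

Step 19
Reactants: 27 (7S,8R)-7-methyl-3-{(2S,3E)-4-[(2S,3S)-3-methyloxolan-2-yl]-2-(triethylsilyloxy)pent-3-en-2-yl}-7,8-bis(triethylsilyloxy)-7,8-dihydro-6H-isochromen-6-one
Product: 28 (7S,8R)-7,8-dihydroxy-3-{(2S,3E)-2-hydroxy-4-[(2S,3S)-3-methyloxolan-2-yl]pent-3-en-2-yl}-7-methyl-7,8-dihydro-6H-isochromen-6-one
Conditions: HF·pyridine, pyridine, THF, 0 °C → rt
Reagents that add atoms: none
Why: Fluoride cleavage of the three triethylsilyl ethers under buffered, weakly acidic conditions, chosen to avoid base-induced retro-aldol cleavage of C7–C8 and acid ionisation of the tertiary allylic carbinol.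

## Compound list

1 | (S)-lactic acid | C[C@H](O)C(=O)O | starting material
2 | pivalaldehyde (2,2-dimethylpropanal) | CC(C)(C)C=O | starting material
3 | (2S,5S)-2-tert-butyl-5-methyl-1,3-dioxolan-4-one | C[C@@H]1O[C@H](C(C)(C)C)OC1=O | intermediate
4 | 3-methylbut-2-enal | CC(C)=CC=O | starting material
5 | (2S,5R)-2-tert-butyl-5-[(1RS)-1-hydroxy-3-methylbut-2-en-1-yl]-5-methyl-1,3-dioxolan-4-one | C[C@]1(C(O)C=C(C)C)O[C@H](C(C)(C)C)OC1=O | intermediate
6 | (2S,3RS)-2,5-dimethylhex-4-ene-1,2,3-triol | C[C@](CO)(C(O)C=C(C)C)O | intermediate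
7 | (2S)-1,2-dihydroxy-2,5-dimethylhex-4-en-3-one | C[C@](CO)(C(=O)C=C(C)C)O | intermediate
8 | (2S)-2,5-dimethyl-1,2-bis(triethylsilyloxy)hex-4-en-3-one | C[C@](CO[Si](CC)(CC)CC)(C(=O)C=C(C)C)O[Si](CC)(CC)CC | intermediate
9 | (2S)-2,5-dimethyl-3-oxo-2-(triethylsilyloxy)hex-4-enal | O=C[C@](C)(O[Si](CC)(CC)CC)C(=O)C=C(C)C | intermediate
10 | (5R,6S)-5-hydroxy-3,6-dimethyl-6-(triethylsilyloxy)cyclohex-2-en-1-one | CC1=CC(=O)[C@@](C)(O[Si](CC)(CC)CC)[C@H](O)C1 | intermediate
11 | (5R,6S)-3,6-dimethyl-5,6-bis(triethylsilyloxy)cyclohex-2-en-1-one | CC1=CC(=O)[C@@](C)(O[Si](CC)(CC)CC)[C@H](O[Si](CC)(CC)CC)C1 | intermediate (not isolated)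
12 | (5R,6S)-3,6-dimethyl-1,5,6-tris(triethylsilyloxy)cyclohexa-1,3-diene | CC1=C[C@@H](O[Si](CC)(CC)CC)[C@](C)(O[Si](CC)(CC)CC)C(O[Si](CC)(CC)CC)=C1 | intermediate
13 | (5R,6S)-4-(dimethoxymethyl)-3,6-dimethyl-5,6-bis(triethylsilyloxy)cyclohex-2-en-1-one (C4 epimers) | CC1=CC(=O)[C@@](C)(O[Si](CC)(CC)CC)[C@H](O[Si](CC)(CC)CC)C1C(OC)OC | intermediate (not isolated)
14 | (4E,5R,6S)-4-(methoxymethylidene)-3,6-dimethyl-5,6-bis(triethylsilyloxy)cyclohex-2-en-1-one | CO/C=C1\C(C)=CC(=O)[C@@](C)(O[Si](CC)(CC)CC)[C@@H]1O[Si](CC)(CC)CC | intermediate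
15 | (R)-lactic acid | C[C@@H](O)C(=O)O | starting material
16 | (2R,5R)-2-tert-butyl-5-methyl-1,3-dioxolan-4-one | C[C@H]1O[C@@H](C(C)(C)C)OC1=O | intermediate
17 | (2E)-3-ethoxy-2-methylprop-2-enal | CCO/C=C(\C)C=O | starting material
18 | (2R,5S)-2-tert-butyl-5-[(1RS,2E)-3-ethoxy-1-hydroxy-2-methylprop-2-en-1-yl]-5-methyl-1,3-dioxolan-4-one | C[C@@]1(C(O)/C(C)=C/OCC)O[C@@H](C(C)(C)C)OC1=O | intermediate (not isolated)
19 | (2R,5S)-2-tert-butyl-5-methyl-5-[(1E)-2-methyl-3-oxoprop-1-en-1-yl]-1,3-dioxolan-4-one | C[C@@]1(/C=C(\C)C=O)O[C@@H](C(C)(C)C)OC1=O | intermediate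
20 | (2R,5S)-2-tert-butyl-5-[(1E,3S,4S)-3-hydroxy-2,4-dimethylhexa-1,5-dien-1-yl]-5-methyl-1,3-dioxolan-4-one | C[C@@]1(/C=C(\C)[C@@H](O)[C@@H](C)C=C)O[C@@H](C(C)(C)C)OC1=O | intermediate
21 | (2R,5S)-2-tert-butyl-5-[(1E,3S,4S)-3,6-dihydroxy-2,4-dimethylhex-1-en-1-yl]-5-methyl-1,3-dioxolan-4-one | C[C@@]1(/C=C(\C)[C@@H](O)[C@@H](C)CCO)O[C@@H](C(C)(C)C)OC1=O | intermediate
22 | (3S,4S,5E)-6-[(2R,4S)-2-tert-butyl-4-methyl-5-oxo-1,3-dioxolan-4-yl]-4-hydroxy-3,5-dimethylhex-5-en-1-yl 4-methylbenzenesulfonate | C[C@@]1(/C=C(\C)[C@@H](O)[C@@H](C)CCOS(=O)(=O)c2ccc(C)cc2)O[C@@H](C(C)(C)C)OC1=O | intermediate (not isolated)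
23 | (2R,5S)-2-tert-butyl-5-methyl-5-{(1E)-2-[(2S,3S)-3-methyloxolan-2-yl]prop-1-en-1-yl}-1,3-dioxolan-4-one | C[C@@]1(/C=C(\C)[C@H]2OCC[C@@H]2C)O[C@@H](C(C)(C)C)OC1=O | intermediate
24 | methyl (2S,3E)-2-hydroxy-2-methyl-4-[(2S,3S)-3-methyloxolan-2-yl]pent-3-enoate | COC(=O)[C@@](C)(O)/C=C(\C)[C@H]1OCC[C@@H]1C | intermediate
25 | methyl (2S,3E)-2-methyl-4-[(2S,3S)-3-methyloxolan-2-yl]-2-(triethylsilyloxy)pent-3-enoate | COC(=O)[C@@](C)(O[Si](CC)(CC)CC)/C=C(\C)[C@H]1OCC[C@@H]1C | intermediate
26 | (4E,5R,6S)-4-(methoxymethylidene)-6-methyl-3-{(3S,4E)-3-methyl-5-[(2S,3S)-3-methyloxolan-2-yl]-2-oxo-3-(triethylsilyloxy)hex-4-en-1-yl}-5,6-bis(triethylsilyloxy)cyclohex-2-en-1-one | CO/C=C1\C(CC(=O)[C@@](C)(O[Si](CC)(CC)CC)/C=C(\C)[C@H]2OCC[C@@H]2C)=CC(=O)[C@@](C)(O[Si](CC)(CC)CC)[C@@H]1O[Si](CC)(CC)CC | intermediate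
27 | (7S,8R)-7-methyl-3-{(2S,3E)-4-[(2S,3S)-3-methyloxolan-2-yl]-2-(triethylsilyloxy)pent-3-en-2-yl}-7,8-bis(triethylsilyloxy)-7,8-dihydro-6H-isochromen-6-one | C/C(=C\[C@](C)(O[Si](CC)(CC)CC)C1=CC2=CC(=O)[C@@](C)(O[Si](CC)(CC)CC)[C@H](O[Si](CC)(CC)CC)C2=CO1)[C@H]1OCC[C@@H]1C | intermediate
28 | (7S,8R)-7,8-dihydroxy-3-{(2S,3E)-2-hydroxy-4-[(2S,3S)-3-methyloxolan-2-yl]pent-3-en-2-yl}-7-methyl-7,8-dihydro-6H-isochromen-6-one | C/C(=C\[C@](C)(O)C1=CC2=CC(=O)[C@@](C)(O)[C@H](O)C2=CO1)[C@H]1OCC[C@@H]1C | target

## Step count and least certain steps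

Total: 19 steps. Longest linear sequence: 12 steps (steps 1–9 and 17–19); the side-chain branch is steps 10–16.

**Step 7 (key step).** Three processes threaten it:
- alkoxide or adventitious hydroxide adds to the non-enolisable β-keto aldehyde and cleaves the C7–C8 bond (deformylation) faster than γ-deprotonation;
- the aldolate re-enolises at C8a and expels the C8 oxygen (vinylogous dehydration);
- facial selectivity at C8 erodes if a polar Felkin–Anh arrangement competes with the dipole-opposed one, or if the aldol reverses.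

**Step 9 (with the enolisation of step 8).** Enolisation may occur toward the C4 methyl instead of C8a, the carbenium ion may attack C5, or the Lewis acid may ionise the allylic C8 silyl ether.

Fallback, from 11 back to 27: 11 is isolated from 10 with TESOTf and 2,6-lutidine at −78 °C. Heating 11 with tert-butoxybis(dimethylamino)methane in toluene, without Lewis acid or silyl dienol ether, condenses the reagent at the ring methylene to give the enaminone (4E,5R,6S)-4-[(dimethylamino)methylidene]-3,6-dimethyl-5,6-bis(triethylsilyloxy)cyclohex-2-en-1-one F1. F1 is acylated with 25 as in step 17 to give (4E,5R,6S)-4-[(dimethylamino)methylidene]-6-methyl-3-{(3S,4E)-3-methyl-5-[(2S,3S)-3-methyloxolan-2-yl]-2-oxo-3-(triethylsilyloxy)hex-4-en-1-yl}-5,6-bis(triethylsilyloxy)cyclohex-2-en-1-one F2. Acetic acid then closes the pyran with loss of dimethylamine, rejoining the route at 27. The site selectivity of this fallback still relies on the preference for the endocyclic dienolate.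

**Step 17.** Attack on the hindered α-silyloxy ester may be too slow, so that reaction at C5 or conjugate addition of the amide base to C1 competes.

Fallback, from 25 and 14 back to 26: DIBAL-H at −78 °C reduces 25 to the aldehyde (2S,3E)-2-methyl-4-[(2S,3S)-3-methyloxolan-2-yl]-2-(triethylsilyloxy)pent-3-enal F3, a far better electrophile. The lithium dienolate of 14 adds to F3 to give the aldol (4E,5R,6S)-3-{(2RS,3S,4E)-2-hydroxy-3-methyl-5-[(2S,3S)-3-methyloxolan-2-yl]-3-(triethylsilyloxy)hex-4-en-1-yl}-4-(methoxymethylidene)-6-methyl-5,6-bis(triethylsilyloxy)cyclohex-2-en-1-one F4. Dess–Martin periodinane oxidises the new carbinol and returns to the route at 26.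

**Step 11.** The aldol may revert during acid treatment, the transposition may stop at the β-hydroxy aldehyde, or the dioxolanone may hydrolyse.

Fallback, from 16 back to 19: the enolate of 16 is hydroxymethylated with monomeric formaldehyde to (2R,5S)-2-tert-butyl-5-(hydroxymethyl)-5-methyl-1,3-dioxolan-4-one F5. Dess–Martin periodinane gives (2R,4S)-2-tert-butyl-4-methyl-5-oxo-1,3-dioxolane-4-carbaldehyde F6, and a Wittig reaction with Ph3P=C(CH3)CHO in toluene at 80 °C gives the E enal 19.

**Step 6.** Cleavage of the primary silyl ether under Swern conditions may be incomplete, or the tertiary silyl ether may be lost as well.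

Fallback, from 8 back to 9: buffered HF·pyridine at 0 °C removes only the primary silyl group to give (2S)-1-hydroxy-2,5-dimethyl-2-(triethylsilyloxy)hex-4-en-3-one F7, and Dess–Martin periodinane with NaHCO3 oxidises it to 9.

## Further compounds

F1 | step 9 | (4E,5R,6S)-4-[(dimethylamino)methylidene]-3,6-dimethyl-5,6-bis(triethylsilyloxy)cyclohex-2-en-1-one | CN(C)/C=C1\C(C)=CC(=O)[C@@](C)(O[Si](CC)(CC)CC)[C@@H]1O[Si](CC)(CC)CC
F2 | step 9 | (4E,5R,6S)-4-[(dimethylamino)methylidene]-6-methyl-3-{(3S,4E)-3-methyl-5-[(2S,3S)-3-methyloxolan-2-yl]-2-oxo-3-(triethylsilyloxy)hex-4-en-1-yl}-5,6-bis(triethylsilyloxy)cyclohex-2-en-1-one | CN(C)/C=C1\C(CC(=O)[C@@](C)(O[Si](CC)(CC)CC)/C=C(\C)[C@H]2OCC[C@@H]2C)=CC(=O)[C@@](C)(O[Si](CC)(CC)CC)[C@@H]1O[Si](CC)(CC)CC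
F3 | step 17 | (2S,3E)-2-methyl-4-[(2S,3S)-3-methyloxolan-2-yl]-2-(triethylsilyloxy)pent-3-enal | O=C[C@@](C)(O[Si](CC)(CC)CC)/C=C(\C)[C@H]1OCC[C@@H]1C
F4 | step 17 | (4E,5R,6S)-3-{(2RS,3S,4E)-2-hydroxy-3-methyl-5-[(2S,3S)-3-methyloxolan-2-yl]-3-(triethylsilyloxy)hex-4-en-1-yl}-4-(methoxymethylidene)-6-methyl-5,6-bis(triethylsilyloxy)cyclohex-2-en-1-one | CO/C=C1\C(CC(O)[C@@](C)(O[Si](CC)(CC)CC)/C=C(\C)[C@H]2OCC[C@@H]2C)=CC(=O)[C@@](C)(O[Si](CC)(CC)CC)[C@@H]1O[Si](CC)(CC)CC
F5 | step 11 | (2R,5S)-2-tert-butyl-5-(hydroxymethyl)-5-methyl-1,3-dioxolan-4-one | C[C@@]1(CO)O[C@@H](C(C)(C)C)OC1=O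
F6 | step 11 | (2R,4S)-2-tert-butyl-4-methyl-5-oxo-1,3-dioxolane-4-carbaldehyde | C[C@@]1(C=O)O[C@@H](C(C)(C)C)OC1=O
F7 | step 6 | (2S)-1-hydroxy-2,5-dimethyl-2-(triethylsilyloxy)hex-4-en-3-one | C[C@](CO)(C(=O)C=C(C)C)O[Si](CC)(CC)CC
A1 | alternative 1 | (2R)-4-(trimethylsilyl)but-3-yn-2-yl N,N-di(propan-2-yl)carbamate | C[C@@H](OC(=O)N(C(C)C)C(C)C)C#C[Si](C)(C)C
A2 | alternative 1 | 4,4,5,5-tetramethyl-2-{(1E)-2-[(2S,3S)-3-methyloxolan-2-yl]prop-1-en-1-yl}-1,3,2-dioxaborolane | C/C(=C\B1OC(C)(C)C(C)(C)O1)[C@H]1OCC[C@@H]1C
A3 | alternative 1 | (3S,4E)-3-methyl-5-[(2S,3S)-3-methyloxolan-2-yl]-1-(trimethylsilyl)hex-4-en-1-yn-3-ol | C/C(=C\[C@](C)(O)C#C[Si](C)(C)C)[C@H]1OCC[C@@H]1C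
A4 | alternative 2 | L-isoleucine, (2S,3S)-2-amino-3-methylpentanoic acid | CC[C@H](C)[C@H](N)C(=O)O
A5 | alternative 2 | (2S,3S)-2-hydroxy-3-methylpentyl 2,2-dimethylpropanoate | CC[C@H](C)[C@H](O)COC(=O)C(C)(C)C
A6 | alternative 2 | [(2S,3S)-3-methyloxolan-2-yl]methyl 2,2-dimethylpropanoate | CC(C)(C)C(=O)OC[C@H]1OCC[C@@H]1C
A7 | alternative 3 | (3S,4Z)-5-[(2R,3R)-3-({[tert-butyl(dimethyl)silyl]oxy}methyl)-3-methyloxiran-2-yl]-3-methylhex-4-en-1-ol | C[C@@H](CCO)/C=C(/C)[C@H]1O[C@]1(C)CO[Si](C)(C)C(C)(C)C
A8 | alternative 3 | (2S,3E)-1-{[tert-butyl(dimethyl)silyl]oxy}-2-methyl-4-[(2S,3S)-3-methyloxolan-2-yl]pent-3-en-2-ol | C/C(=C\[C@](C)(O)CO[Si](C)(C)C(C)(C)C)[C@H]1OCC[C@@H]1C
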